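The synthesis rests on cutting the bond between the bridge CH2 and ring C (the 2-hydroxyphenyl ring). The bridge carbon hangs on C3' of ring A (the acyl-bearing ring) between the oxygen-bearing C2' and C4', so ring A can react as an o-quinone methide (C2'=O, C3'=CH2). The key step is a boron-templated three-component union of a 4'-benzyloxy-2'-hydroxychalcone, formaldehyde and 2-(benzyloxy)phenylboronic acid. Boron held on O2' first delivers formaldehyde to C3', the only free ortho position. It then passes its own aryl group, by the ipso carbon, to the unmasked methide carbon. O-Methylation of the 2'-OH and one hydrogenation (alkene, two benzyl ethers) complete four steps.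

Key step: step 2

Assumption: the target SMILES holds no stereocentre and no stereogenic double bond, so the compound is achiral and needs no enantiocontrol. Locants: ring A carries C1' acyl, C2' OMe, C3' CH2 and C4' OH; ring B is the phenyl of the chain; ring C is the 2-hydroxyphenyl ring.

Step 1
Reactants: 1 1-[4-(benzyloxy)-2-hydroxyphenyl]ethanone (4'-benzyloxy-2'-hydroxyacetophenone); 2 benzaldehyde
Product: 3 (E)-1-[4-(benzyloxy)-2-hydroxyphenyl]-3-phenylprop-2-en-1-one
Conditions: KOH (50% aq), EtOH, rt; then 1 M HCl
Reagents that add atoms: none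
Why: Claisen–Schmidt aldol condensation, in which the enolate of the methyl ketone adds to non-enolisable benzaldehyde and E1cB loss of hydroxide gives the conjugated, thermodynamically favoured E-enone, while the benzyl ether is inert and the strongly basic medium keeps the 2'-phenoxide from closing to the flavanone.

Step 2
Reactants: 3 (E)-1-[4-(benzyloxy)-2-hydroxyphenyl]-3-phenylprop-2-en-1-one; 4 formaldehyde (used as paraformaldehyde); 5 2-(benzyloxy)phenylboronic acid
Product: 8 (E)-1-{4-(benzyloxy)-3-[2-(benzyloxy)benzyl]-2-hydroxyphenyl}-3-phenylprop-2-en-1-one, via benzodioxaborin 6 (not isolated), via boron-bound o-quinone methide 7 (not isolated)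
Conditions: (CH2O)n (3 equiv), 5 (1.5 equiv), EtCO2H (0.3 equiv), 4 Å MS, PhMe, 80 °C, then 115 °C (sealed tube); H2O work-up
Reagents that add atoms: none
Why: Condensation of the 2'-OH of 3 with 5 gives an aryloxyboronate whose boron binds formaldehyde and delivers it to C3' through a six-membered cyclic transition state, and loss of water gives 6. At the higher temperature the carboxylic acid helps the benzylic C–O bond of 6 to ionise, assisted by O2' and the 4'-benzyloxy group that flank C3', to the boron-bound o-quinone methide 7, whose boron is completed to a borate by carboxylate or a second boronic acid molecule. The electron-rich 2-(benzyloxy)phenyl group then migrates from boron to the methide carbon through a six-membered transition state (B, O2', C2', C3', CH2, ipso-C), which rearomatises ring A, and the aryl borate is hydrolysed to 8 on work-up. The closest known reaction types are the boronic-acid-templated ortho-hydroxyalkylation of phenols (benzodioxaborin synthesis) and the three-component phenol/aldehyde/boronate condensation that runs through an o-quinone methide with Petasis-type aryl transfer. The only ring closed is the transient six-membered 1,3,2-dioxaborin of 6 (closed by B–O condensation after the cyclic C–C bond formation and reopened in the same flask), and no stereocentre is created. The step needs C3' rather than C5' on ring A (C3' is the only free position ortho to the boron-bearing O2'), the ipso carbon of ring C (fixed by the C–B bond and the cyclic transfer), cross- rather than homo-coupling (5 alone does not condense with formaldehyde) and an untouched side chain (the enone has no enolisable α-CH2, and boron chelated between O2' and the ketone oxygen points away from the β-carbon, so conjugate arylation is out of reach).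

Step 3
Reactants: 8 (E)-1-{4-(benzyloxy)-3-[2-(benzyloxy)benzyl]-2-hydroxyphenyl}-3-phenylprop-2-en-1-one
Product: 9 (E)-1-{4-(benzyloxy)-3-[2-(benzyloxy)benzyl]-2-methoxyphenyl}-3-phenylprop-2-en-1-one
Conditions: MeI, K2CO3, DMF, 45 °C
Reagents that add atoms: iodomethane, CI
Why: Williamson O-methylation, in which the single free OH of 8 is deprotonated by carbonate in a dipolar aprotic solvent (breaking its hydrogen bond to the ketone) and alkylated by MeI, while any flavanone formed by reversible oxa-Michael closure reopens by E1cB under the same base and is drained to 9.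

Step 4
Reactants: 9 (E)-1-{4-(benzyloxy)-3-[2-(benzyloxy)benzyl]-2-methoxyphenyl}-3-phenylprop-2-en-1-one
Product: 10 1-[4-hydroxy-3-(2-hydroxybenzyl)-2-methoxyphenyl]-3-phenylpropan-1-one (target)
Conditions: H2 (1 atm), 10% Pd/C, EtOAc–EtOH, rt, stopped after uptake of 3 equiv H2
Reagents that add atoms: none
Why: Heterogeneous catalytic hydrogenation and hydrogenolysis, in which Pd/C saturates the enone C=C first and then cleaves both aryl benzyl ethers, while the electron-rich aryl ketone, the diarylmethane CH2 and the methyl ether should survive at 1 atm, and the alkene geometry is erased in an achiral product.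

Compound list
1 | 1-[4-(benzyloxy)-2-hydroxyphenyl]ethanone | CC(=O)c1ccc(OCc2ccccc2)cc1O | starting material
2 | benzaldehyde | O=Cc1ccccc1 | starting material
3 | (E)-1-[4-(benzyloxy)-2-hydroxyphenyl]-3-phenylprop-2-en-1-one | O=C(/C=C/c1ccccc1)c1ccc(OCc2ccccc2)cc1O | intermediate
4 | formaldehyde (as paraformaldehyde) | C=O | starting material
5 | 2-(benzyloxy)phenylboronic acid | OB(O)c1ccccc1OCc1ccccc1 | starting material
6 | (E)-1-{5-(benzyloxy)-2-[2-(benzyloxy)phenyl]-4H-1,3,2-benzodioxaborin-8-yl}-3-phenylprop-2-en-1-one (not isolated) | O=C(/C=C/c1ccccc1)c1ccc(OCc2ccccc2)c2c1OB(c1ccccc1OCc1ccccc1)OC2 | intermediate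
7 | ring-opened isomer of 6: o-quinone methide of ring A (C2'=O, C3'=CH2) with its oxygen held on the arylboron unit, drawn as the formal zwitterion (not isolated) | C=C1C(=[O+]B([O-])c2ccccc2OCc2ccccc2)C(C(=O)/C=C/c2ccccc2)=CC=C1OCc1ccccc1 | intermediate
8 | (E)-1-{4-(benzyloxy)-3-[2-(benzyloxy)benzyl]-2-hydroxyphenyl}-3-phenylprop-2-en-1-one | O=C(/C=C/c1ccccc1)c1ccc(OCc2ccccc2)c(Cc2ccccc2OCc2ccccc2)c1O | intermediate
9 | (E)-1-{4-(benzyloxy)-3-[2-(benzyloxy)benzyl]-2-methoxyphenyl}-3-phenylprop-2-en-1-one | COc1c(C(=O)/C=C/c2ccccc2)ccc(OCc2ccccc2)c1Cc1ccccc1OCc1ccccc1 | intermediate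
10 | 1-[4-hydroxy-3-(2-hydroxybenzyl)-2-methoxyphenyl]-3-phenylpropan-1-one | COc1c(C(=O)CCc2ccccc2)ccc(O)c1Cc1ccccc1O | target

Total step count: 4. Longest linear sequence: 4 steps (1 → 3 → 8 → 9 → 10).

Steps most likely to fail

Step 2. The hydroxymethylation may stall because the ketone oxygen occupies the single vacant site of boron. The boronic acid may protodeboronate at 115 °C. The methide may also oligomerise faster than the aryl group migrates. The fallback sets out from 3 and comes back at 9, and makes the same CH–aryl bond by carbonyl addition instead of methide capture. Magnesium-mediated ortho-formylation (MgCl2, Et3N, (CH2O)n, MeCN, reflux; Casnati–Skattebøl) uses six-coordinate magnesium, which can hold phenoxide, ketone and formaldehyde at once. It should give (E)-6-(benzyloxy)-2-hydroxy-3-(3-phenylprop-2-enoyl)benzaldehyde F1. MeI/K2CO3 in DMF should give (E)-6-(benzyloxy)-2-methoxy-3-(3-phenylprop-2-enoyl)benzaldehyde F2. 2-(Benzyloxy)phenylmagnesium bromide F3 (from 1-(benzyloxy)-2-bromobenzene and Mg in THF) is added at −78 °C to the aldehyde, the most electrophilic carbonyl group. This should give racemic (E)-1-{4-(benzyloxy)-3-[[2-(benzyloxy)phenyl](hydroxy)methyl]-2-methoxyphenyl}-3-phenylprop-2-en-1-one F4. Ionic reduction of this doubly activated carbinol (Et3SiH, 1.1 equiv, TFA, CH2Cl2, 0 °C) should give 9 and erase the stereocentre.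

Step 3. O-Alkylation of the hindered, hydrogen-bonded phenoxide may be slow, so that intramolecular oxa-Michael ring closure of the 2'-hydroxychalcone takes over. The fallback sets out from 8 and comes back at 10, and removes the Michael acceptor before the methylation. A hydrogenation that spares benzyl ethers (H2, Pd/C poisoned with Ph2S, EtOAc) should give 1-{4-(benzyloxy)-3-[2-(benzyloxy)benzyl]-2-hydroxyphenyl}-3-phenylpropan-1-one F5. The phenol can then be forced (Me2SO4, Cs2CO3, DMF, 60 °C) to 1-{4-(benzyloxy)-3-[2-(benzyloxy)benzyl]-2-methoxyphenyl}-3-phenylpropan-1-one F6. Ordinary hydrogenolysis (H2, Pd/C, EtOAc–EtOH) should then give 10.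

Step 4. The aryl ketone may be over-reduced (carbonyl hydrogenation followed by benzylic hydrogenolysis) before both benzyl ethers are cleaved. The fallback sets out from 9 and comes back at 10, and separates the two tasks so that no hydrogenolysis-active catalyst meets the ketone for long. Acidolytic debenzylation with a cation scavenger (TFA, pentamethylbenzene, CH2Cl2, rt) should give (E)-1-[4-hydroxy-3-(2-hydroxybenzyl)-2-methoxyphenyl]-3-phenylprop-2-en-1-one F7. Alkene-selective homogeneous hydrogenation (H2, (Ph3P)3RhCl, benzene–EtOH) should then give 10.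

Further compounds
F1 | step 2 | (E)-6-(benzyloxy)-2-hydroxy-3-(3-phenylprop-2-enoyl)benzaldehyde | O=Cc1c(O)c(C(=O)/C=C/c2ccccc2)ccc1OCc1ccccc1
F2 | step 2 | (E)-6-(benzyloxy)-2-methoxy-3-(3-phenylprop-2-enoyl)benzaldehyde | COc1c(C(=O)/C=C/c2ccccc2)ccc(OCc2ccccc2)c1C=O
F3 | step 2 | 2-(benzyloxy)phenylmagnesium bromide | Br[Mg]c1ccccc1OCc1ccccc1
F4 | step 2 | (E)-1-{4-(benzyloxy)-3-[[2-(benzyloxy)phenyl](hydroxy)methyl]-2-methoxyphenyl}-3-phenylprop-2-en-1-one (racemic) | COc1c(C(=O)/C=C/c2ccccc2)ccc(OCc2ccccc2)c1C(O)c1ccccc1OCc1ccccc1
F5 | step 3 | 1-{4-(benzyloxy)-3-[2-(benzyloxy)benzyl]-2-hydroxyphenyl}-3-phenylpropan-1-one | O=C(CCc1ccccc1)c1ccc(OCc2ccccc2)c(Cc2ccccc2OCc2ccccc2)c1O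
F6 | step 3 | 1-{4-(benzyloxy)-3-[2-(benzyloxy)benzyl]-2-methoxyphenyl}-3-phenylpropan-1-one | COc1c(C(=O)CCc2ccccc2)ccc(OCc2ccccc2)c1Cc1ccccc1OCc1ccccc1
F7 | step 4 | (E)-1-[4-hydroxy-3-(2-hydroxybenzyl)-2-methoxyphenyl]-3-phenylprop-2-en-1-one | COc1c(C(=O)/C=C/c2ccccc2)ccc(O)c1Cc1ccccc1O
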